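A direct plan would acylate 4-methylresorcinol with isovaleryl chloride to ketone A1, join two molecules of A1 with formaldehyde to the bridged bis(ketone) A2, and add the two missing ring oxygens last. For this, A2 would be turned into the tetrapivalate bis(O-methyl oxime) A3, whose oximes would direct a twofold Pd(OAc)2/PhI(OAc)2 C–H methoxylation in methanol to A4, before deoximation and ester cleavage. Its weakest steps would be:
- the double C–H methoxylation, which would have to succeed twice on one molecule at crowded ring carbons, with methoxide outcompeting acetate transfer;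
- the making and removal of two oxime ethers and four pivalates, four steps that would add length and no skeletal complexity;
- the reductive deoximation (TiCl3) of hindered oxime ethers, which would have to spare four aryl esters.

The route would build both benzene rings rather than buy them. Each ring is cut at C3'–C4' and C1'–C2', which reveals dimethyl glutarate (the bridge CH2, C3'/C3''' and C2'/C2''') and two molecules of a 4-methoxy-2-pyranone (C4', C5', C6', C1' and the isovaleryl chain). In one operation the glutarate bis-enolate should open both lactones and the released ketone enolates should close onto the glutarate esters, forming four C–C bonds, both hexasubstituted rings and the diarylmethane. Because the three ring oxygens stem from a lactone carbonyl, an ester carbonyl and a preformed enol ether, the methyl ether is placed by construction: no C–H oxygenation, directing group or phenol protection remains.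

Key step: step 4

Remark: 4 (racemic) and 9 (mixture of diastereomers) carry uncontrolled stereocentres; all of them become sp2 carbons in steps 2 and 4, and the target is achiral.

Step 1
Reactants: 1 ethyl 2-methyl-3-oxobutanoate; 2 ethyl 3-methylbutanoate
Product: 4 ethyl 2,7-dimethyl-3,5-dioxooctanoate, via dilithium bis-enolate 3 (not isolated)
Conditions: 1 (2.2 equiv), LiN(iPr)2 (4.4 equiv), THF, −78 to 0 °C; then 2 (1.0 equiv), 0 °C to rt; aq. HCl
Reagents that add atoms: ethyl 3-methylbutanoate (2), CCOC(=O)CC(C)C
Why: Claisen-type acylation of a β-keto ester dianion should take place at its terminal carbon, the more basic and more nucleophilic of the two carbanion sites, and the dianion is taken in twofold amount because the diketo ester formed is more acidic than its precursor and protonates one equivalent.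

Step 2
Reactants: 4 ethyl 2,7-dimethyl-3,5-dioxooctanoate
Product: 5 4-hydroxy-3-methyl-6-(2-methylpropyl)-2H-pyran-2-one
Conditions: DBU (1.5 equiv), toluene, reflux; aq. HCl
Reagents that add atoms: none
Why: Base-mediated enol lactonisation should occur because the enolate oxygen of the C5 ketone can attack the ester through a six-membered transition state and expel ethoxide, the conjugated 4-hydroxy-2-pyranone being the thermodynamic product.

Step 3
Reactants: 5 4-hydroxy-3-methyl-6-(2-methylpropyl)-2H-pyran-2-one
Product: 6 4-methoxy-3-methyl-6-(2-methylpropyl)-2H-pyran-2-one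
Conditions: Me2SO4 (1.2 equiv), K2CO3 (2 equiv), acetone, reflux
Reagents that add atoms: dimethyl sulfate, COS(=O)(=O)OC
Why: Williamson-type O-methylation of the vinylogous acid with a hard electrophile should give the 4-methoxy-2-pyranone, the usual outcome for 4-hydroxy-2-pyranones under these conditions, and it fixes the future 6'-OCH3 while the other two future ring oxygens are not yet phenols.

Step 4
Reactants: 6 4-methoxy-3-methyl-6-(2-methylpropyl)-2H-pyran-2-one (2 equiv); 7 dimethyl glutarate
Product: 10 3',3'''-methylenebis(2',4'-dihydroxy-6'-methoxy-β,5'-dimethylbutyrophenone), via dilithium glutarate bis-enolate 8 (not isolated), via open-chain bis(keto ester) 9 (not isolated)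
Conditions: 7 (1.0 equiv), LiN(iPr)2 (2.1 equiv), THF, −78 °C; then 6 (2.2 equiv), −78 to −20 °C; then NaOMe (3 equiv), MeOH, rt to 50 °C, argon; aq. HCl
Reagents that add atoms: dimethyl glutarate (7), COC(=O)CCCC(=O)OC
Why: Proposed new method: each enolate carbon of 8 should add to the lactone carbonyl (C2) of a molecule of 6, the tetrahedral intermediate should open with the ring oxygen leaving as the enolate of the isobutyl ketone to give 9 as its twofold vinylogous diketonate, and in this anion the former pyranone C5, held cis to the new ketone by the former C3=C4 double bond, should attack the adjacent glutarate ester in a Dieckmann-type Claisen condensation, after which loss of methoxide and enolisation give the phenol. The closest known reaction types are the attack of ester-bearing carbanions on the lactone carbonyl of 4-methoxy-2-pyranones with ring opening and onward Claisen closure, and the Claisen cyclisation of 3,5,7-trioxoalkanoates to acylphloroglucinols; what is new is that the pyranone's own C5 returns to the ester of the nucleophile, so that four pyranone carbons and two ester carbons become a benzene ring, twice in one molecule. Each benzene ring is closed by a 6-exo-trig acyl substitution that forms the C1'–C2' bond after the intermolecular C3'–C4' bond, and no stereocentre is formed because the α-carbons of 9 become aromatic. The regiochemistry of the ether is fixed by the origin of the oxygens, 4'-OH being the lactone carbonyl, 2'-OH the glutarate ester carbonyl and 6'-OCH3 the enol ether of 6. Other closures are shut off by the substrate: the methylated oxygen cannot relactonise onto the ester, the methyl-bearing carbon could only give a four-membered ring or, across the bridge, a non-enolisable diketone that methoxide reopens, and aldol attack of a glutarate α-carbon on the isobutyl ketone would give a ring with a quaternary carbon that cannot aromatise and reverts. The step needs carbonyl addition to outrun proton transfer from the isobutyl CH2 of 6, which the preformed enolate at −78 °C should favour, and needs a base for ring closure that does not deprotonate each arm a second time, which is why methoxide in methanol and not more amide is added.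

**Compound list**

1 | ethyl 2-methyl-3-oxobutanoate (ethyl 2-methylacetoacetate, racemic) | CCOC(=O)C(C)C(C)=O | starting material
2 | ethyl 3-methylbutanoate (ethyl isovalerate) | CCOC(=O)CC(C)C | starting material
3 | dilithium bis-enolate of 1 (deprotonated at C2 and C4) | [Li+].[Li+].C=C([O-])C(C)=C([O-])OCC | intermediate
4 | ethyl 2,7-dimethyl-3,5-dioxooctanoate (racemic at C2) | CCOC(=O)C(C)C(=O)CC(=O)CC(C)C | intermediate
5 | 4-hydroxy-3-methyl-6-(2-methylpropyl)-2H-pyran-2-one | CC(C)Cc1cc(O)c(C)c(=O)o1 | intermediate
6 | 4-methoxy-3-methyl-6-(2-methylpropyl)-2H-pyran-2-one | COc1cc(CC(C)C)oc(=O)c1C | intermediate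
7 | dimethyl glutarate (dimethyl pentanedioate) | COC(=O)CCCC(=O)OC | starting material
8 | dilithium bis-enolate of 7 (dilithium 1,5-dimethoxypenta-1,4-diene-1,5-diolate) | [Li+].[Li+].COC([O-])=CCC=C([O-])OC | intermediate
9 | dimethyl 2,4-bis[(2E)-3-methoxy-2,7-dimethyl-5-oxooct-2-enoyl]pentanedioate (mixture of diastereomers at C2 and C4) | COC(=O)C(C(=O)/C(C)=C(/OC)CC(=O)CC(C)C)CC(C(=O)OC)C(=O)/C(C)=C(/OC)CC(=O)CC(C)C | intermediate
10 | 3',3'''-methylenebis(2',4'-dihydroxy-6'-methoxy-β,5'-dimethylbutyrophenone), i.e. bis[2,6-dihydroxy-4-methoxy-3-methyl-5-(3-methylbutanoyl)phenyl]methane | COc1c(C)c(O)c(Cc2c(O)c(C)c(OC)c(C(=O)CC(C)C)c2O)c(O)c1C(=O)CC(C)C | target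

Total step count: 4. Longest linear sequence: 4 (1 → 4 → 5 → 6 → 10).

Steps most likely to fail

Step 4. The enolate may abstract a proton from the isobutyl CH2 of 6, or add at C6 or C4 of the pyranone, in place of adding to the lactone carbonyl; the arms may also open without closing. The fallback uses known chemistry, sets out from 2 and returns at 10, giving up the de novo ring synthesis.
- Ester 2 would be saponified (NaOH, aq. EtOH; HCl) to 3-methylbutanoic acid F1.
- F1 would acylate commercial 2-methylbenzene-1,3,5-triol (BF3·OEt2, 80 °C, Friedel–Crafts) to 1-(2,4,6-trihydroxy-3-methylphenyl)-3-methylbutan-1-one F2.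
- MOMCl (2.2 equiv) and iPr2NEt would protect the para and the less hindered ortho hydroxyl, leaving the hydrogen-bonded hydroxyl next to the methyl group free, to give 1-[2-hydroxy-4,6-bis(methoxymethoxy)-3-methylphenyl]-3-methylbutan-1-one F3.
- MeI and K2CO3 in DMF would methylate that hydroxyl to 1-[2-methoxy-4,6-bis(methoxymethoxy)-3-methylphenyl]-3-methylbutan-1-one F4.
- HCl in MeOH would free 1-(4,6-dihydroxy-2-methoxy-3-methylphenyl)-3-methylbutan-1-one F5.
- Aqueous formaldehyde (0.5 equiv) with NaOH would join two molecules of F5 at their only free ring carbon (hydroxymethylation, then capture of the ortho-quinone methide) to give 10.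

Step 1. Proton transfer from the newly formed, more acidic diketo ester to the dianion, and Claisen self-condensation of 2, may leave the acylation incomplete. The fallback sets out from 1 (through its bis-enolate 3) and returns at 4. The same bis-enolate would instead undergo aldol addition to 3-methylbutanal (THF, −78 °C), which consumes no second equivalent of base, to give ethyl 5-hydroxy-2,7-dimethyl-3-oxooctanoate F6. Oxidation of the secondary alcohol with Dess–Martin periodinane would then give 4.

Step 3. Methylation may occur at the lactone carbonyl oxygen (giving the 2-methoxy-4-pyranone) or at C3. The fallback sets out from 5 and returns at 6, and forms the C4–O bond in place of the O–CH3 bond. Compound 5 would be converted (P2O5, Bu4NBr, toluene, 100 °C) into 4-bromo-3-methyl-6-(2-methylpropyl)-2H-pyran-2-one F7. NaOMe in MeOH would then replace bromide at C4 by addition–elimination to give 6.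

Further compounds
F1 | step 4 | 3-methylbutanoic acid | CC(C)CC(=O)O
F2 | step 4 | 1-(2,4,6-trihydroxy-3-methylphenyl)-3-methylbutan-1-one | Cc1c(O)cc(O)c(C(=O)CC(C)C)c1O
F3 | step 4 | 1-[2-hydroxy-4,6-bis(methoxymethoxy)-3-methylphenyl]-3-methylbutan-1-one | COCOc1cc(OCOC)c(C(=O)CC(C)C)c(O)c1C
F4 | step 4 | 1-[2-methoxy-4,6-bis(methoxymethoxy)-3-methylphenyl]-3-methylbutan-1-one | COCOc1cc(OCOC)c(C(=O)CC(C)C)c(OC)c1C
F5 | step 4 | 1-(4,6-dihydroxy-2-methoxy-3-methylphenyl)-3-methylbutan-1-one | COc1c(C)c(O)cc(O)c1C(=O)CC(C)C
F6 | step 1 | ethyl 5-hydroxy-2,7-dimethyl-3-oxooctanoate | CCOC(=O)C(C)C(=O)CC(O)CC(C)C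
F7 | step 3 | 4-bromo-3-methyl-6-(2-methylpropyl)-2H-pyran-2-one | CC(C)Cc1cc(Br)c(C)c(=O)o1
A1 | direct plan | 1-(2,4-dihydroxy-5-methylphenyl)-3-methylbutan-1-one | Cc1cc(C(=O)CC(C)C)c(O)cc1O
A2 | direct plan | bis[2,6-dihydroxy-3-methyl-5-(3-methylbutanoyl)phenyl]methane | Cc1cc(C(=O)CC(C)C)c(O)c(Cc2c(O)c(C)cc(C(=O)CC(C)C)c2O)c1O
A3 | direct plan | bis{3-[(1E)-N-methoxy-3-methylbutanimidoyl]-5-methyl-2,6-bis(pivaloyloxy)phenyl}methane | Cc1cc(/C(CC(C)C)=N/OC)c(OC(=O)C(C)(C)C)c(Cc2c(OC(=O)C(C)(C)C)c(C)cc(/C(CC(C)C)=N/OC)c2OC(=O)C(C)(C)C)c1OC(=O)C(C)(C)C
A4 | direct plan | bis{4-methoxy-3-[(1E)-N-methoxy-3-methylbutanimidoyl]-5-methyl-2,6-bis(pivaloyloxy)phenyl}methane | COc1c(C)c(OC(=O)C(C)(C)C)c(Cc2c(OC(=O)C(C)(C)C)c(C)c(OC)c(/C(CC(C)C)=N/OC)c2OC(=O)C(C)(C)C)c(OC(=O)C(C)(C)C)c1/C(CC(C)C)=N/OC
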